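**Retrosynthetic overview**

- The strategy rests on the vicinal C7(OH)–C8(O‑aryl) pair that joins the syringyl ring to C9. It is read as the syn H/OH adduct across a (Z)‑C7=C8 enol ether whose oxygen is O4′ of the 2,6‑dimethoxyphenoxy ring, and the 3‑hydroxypropyl arm on that ring is read as the anti‑Markovnikov hydrate of an allyl group.
- Disconnections, last to first: C7–OH/C8–H together with the propanol C–OH (one asymmetric hydroboration–oxidation), C7=C8 (Horner–Wadsworth–Emmons), C8–O4′ (rhodium‑carbenoid O–H insertion of 4‑allyl‑2,6‑dimethoxyphenol into triethyl diazophosphonoacetate).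
- No ring is formed at any stage. Both benzene rings are bought (syringaldehyde, 4‑allyl‑2,6‑dimethoxyphenol) and only the three‑carbon chain between them is built.
- Protection: aryl TIPS and primary TBS, both removed by buffered fluoride in the last step.

Key step: step 7

Assumption: carbons are numbered as in 8‑O‑4′ neolignans (C7 benzylic carbinol, C8 aryloxy carbon, C9 primary carbinol) and the SMILES is read as the erythro (7R,8S) isomer; the facial sense quoted for the isopinocampheylborane antipode is a prediction by analogy with trisubstituted aryl alkenes, to be checked on the first run (Mosher ester at C7), the antipodal reagent being equally accessible.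

**Route**

Step 1
Reactants: 1 syringaldehyde
Product: 2 3,5-dimethoxy-4-(triisopropylsilyloxy)benzaldehyde
Conditions: TIPSCl, imidazole, DMAP (cat.), DMF, rt
Reagents that add atoms: triisopropylsilyl chloride, CC(C)[Si](Cl)(C(C)C)C(C)C
Why: Imidazole‑promoted O‑silylation caps the acidic phenol that would otherwise quench the phosphonate anion and the hydride reagents, and the bulky aryl TIPS ether should tolerate NaH, iBu2AlH and boranes yet fall to fluoride at the end.

Step 2
Reactants: 3 triethyl phosphonoacetate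
Product: 4 triethyl diazophosphonoacetate
Conditions: 4-acetamidobenzenesulfonyl azide, DBU, MeCN, 0 °C → rt
Reagents that add atoms: 4-acetamidobenzenesulfonyl azide, CC(=O)Nc1ccc(cc1)S(=O)(=O)N=[N+]=[N-]
Why: Regitz diazo transfer, in which the phosphonoacetate carbanion attacks the terminal azide nitrogen and the triazene adduct collapses to the diazo compound and the sulfonamide.

Step 3
Reactants: 5 4-allyl-2,6-dimethoxyphenol; 4 triethyl diazophosphonoacetate
Product: 6 triethyl 2-(4-allyl-2,6-dimethoxyphenoxy)phosphonoacetate (racemic)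
Conditions: Rh2(OAc)4 (2 mol%), toluene, 80 °C, slow addition of 4 to 5 (slight excess)
Reagents that add atoms: none
Why: Rhodium‑carbenoid O–H insertion, in which the electrophilic acceptor/acceptor carbenoid from the divalent‑rhodium carboxylate dimer is captured by the phenol oxygen (oxonium ylide, then proton shift) faster than it cyclopropanates the unactivated allyl group, so the C8–O4′ bond is formed on a phosphonate ready for olefination.

Step 4
Reactants: 6 triethyl 2-(4-allyl-2,6-dimethoxyphenoxy)phosphonoacetate; 2 3,5-dimethoxy-4-(triisopropylsilyloxy)benzaldehyde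
Product: 7 ethyl (Z)-2-(4-allyl-2,6-dimethoxyphenoxy)-3-[3,5-dimethoxy-4-(triisopropylsilyloxy)phenyl]acrylate
Conditions: NaH, THF, 0 °C → rt; chromatographic removal of the minor E isomer
Reagents that add atoms: none
Why: Horner–Wadsworth–Emmons olefination forms C7=C8, and with an aryl aldehyde the reversible addition should funnel to the isomer with the aryl group trans to the ester (the Z enol ether), which is purified here so that geometrically pure material reaches the key step.

Step 5
Reactants: 7 ethyl (Z)-2-(4-allyl-2,6-dimethoxyphenoxy)-3-[3,5-dimethoxy-4-(triisopropylsilyloxy)phenyl]acrylate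
Product: 8 (Z)-2-(4-allyl-2,6-dimethoxyphenoxy)-3-[3,5-dimethoxy-4-(triisopropylsilyloxy)phenyl]prop-2-en-1-ol
Conditions: iBu2AlH, CH2Cl2, −78 °C; aq potassium sodium tartrate work-up
Reagents that add atoms: none
Why: 1,2‑Reduction of the conjugated ester by the aluminium hydride at low temperature should give the allylic alcohol without touching the enol ether, the terminal alkene or the aryl silyl ether, and the double‑bond geometry is not affected.

Step 6
Reactants: 8 (Z)-2-(4-allyl-2,6-dimethoxyphenoxy)-3-[3,5-dimethoxy-4-(triisopropylsilyloxy)phenyl]prop-2-en-1-ol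
Product: 9 tert-butyldimethylsilyl ether of 8
Conditions: TBSCl, imidazole, CH2Cl2, 0 °C → rt
Reagents that add atoms: tert-butyldimethylsilyl chloride, CC(C)(C)[Si](C)(C)Cl
Why: Standard silylation of the primary allylic alcohol, which keeps C9–OH from consuming borane or delivering it intramolecularly in the next step.

Step 7
Reactants: 9 tert-butyldimethylsilyl ether of 8
Product: 11 (1R,2S)-3-(tert-butyldimethylsilyloxy)-1-[3,5-dimethoxy-4-(triisopropylsilyloxy)phenyl]-2-[4-(3-hydroxypropyl)-2,6-dimethoxyphenoxy]propan-1-ol, via bis(isopinocampheylboryl) adduct 10 (not isolated)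
Conditions: IpcBH2 prepared from (−)-α-pinene (BF3-free stock solution, 3.5 equiv), THF, −25 °C; then 30% H2O2, 3 M aq NaOAc, 0 °C → rt
Reagents that add atoms: monoisopinocampheylborane from (−)-α-pinene, B[C@H]1C[C@H]2C[C@@H]([C@@H]1C)C2(C)C (its boron and isopinocampheyl group stay only in 10); hydrogen peroxide, OO
Why: Proposed new method: the B–H bond of the chiral monoalkylborane adds in a concerted four‑centre syn fashion across the (Z)‑C7=C8 enol ether, boron going to C7 (the CH carbon β to the enol oxygen) and hydrogen to C8, while a second equivalent adds anti‑Markovnikov to the allyl terminus; peroxide then converts both C–B bonds into C–OH with retention (1,2‑shift of carbon from boron to oxygen). The closest known reaction types are IpcBH2 hydroboration–oxidation of trisubstituted aryl alkenes and racemic hydroboration–oxidation of enol ethers that places boron β to oxygen; the enantioselective use on a 2‑aryloxy enol ether is the untested part. No ring is closed. C7 and C8 are created together: their erythro relationship is dictated by the Z geometry of 9 (syringyl ring cis to the aryloxy oxygen) combined with syn addition and retentive oxidation, and their absolute sense (7R,8S) by the isopinocampheyl group on boron, the reagent from (−)‑α‑pinene being the one predicted by analogy to attack the required face. The step therefore needs facial selectivity only, because regiochemistry is secured twice over by the polarisation of the enol ether and by the lower substitution at C7, and because both alkenes are meant to react no chemoselectivity is asked for. Loss of the aryloxy group by β‑elimination from the C7 borane is countered by a BF3‑free reagent, −25 °C and immediate cold acetate‑buffered oxidation.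

Step 8
Reactants: 11 (1R,2S)-3-(tert-butyldimethylsilyloxy)-1-[3,5-dimethoxy-4-(triisopropylsilyloxy)phenyl]-2-[4-(3-hydroxypropyl)-2,6-dimethoxyphenoxy]propan-1-ol
Product: 12 (1R,2S)-1-(4-hydroxy-3,5-dimethoxyphenyl)-2-[4-(3-hydroxypropyl)-2,6-dimethoxyphenoxy]propane-1,3-diol (target, 7R,8S erythro)
Conditions: Bu4NF, AcOH, THF, 0 °C → rt
Reagents that add atoms: none
Why: Fluoride‑mediated desilylation should cleave the aryl TIPS and the primary TBS ether in one operation, and the acetic acid buffer keeps the freed syringyl phenol protonated so that no quinone methide can form and scramble C7.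

**Compound list**

1 | syringaldehyde (4-hydroxy-3,5-dimethoxybenzaldehyde) | COc1cc(C=O)cc(OC)c1O | starting material
2 | 3,5-dimethoxy-4-(triisopropylsilyloxy)benzaldehyde | COc1cc(C=O)cc(OC)c1O[Si](C(C)C)(C(C)C)C(C)C | intermediate
3 | triethyl phosphonoacetate | CCOC(=O)CP(=O)(OCC)OCC | starting material
4 | triethyl diazophosphonoacetate | CCOC(=O)C(=[N+]=[N-])P(=O)(OCC)OCC | intermediate
5 | 4-allyl-2,6-dimethoxyphenol | COc1cc(CC=C)cc(OC)c1O | starting material
6 | triethyl 2-(4-allyl-2,6-dimethoxyphenoxy)phosphonoacetate (racemic) | CCOC(=O)C(Oc1c(OC)cc(CC=C)cc1OC)P(=O)(OCC)OCC | intermediate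
7 | ethyl (Z)-2-(4-allyl-2,6-dimethoxyphenoxy)-3-[3,5-dimethoxy-4-(triisopropylsilyloxy)phenyl]acrylate | CCOC(=O)/C(Oc1c(OC)cc(CC=C)cc1OC)=C/c1cc(OC)c(O[Si](C(C)C)(C(C)C)C(C)C)c(OC)c1 | intermediate
8 | (Z)-2-(4-allyl-2,6-dimethoxyphenoxy)-3-[3,5-dimethoxy-4-(triisopropylsilyloxy)phenyl]prop-2-en-1-ol | OC/C(Oc1c(OC)cc(CC=C)cc1OC)=C/c1cc(OC)c(O[Si](C(C)C)(C(C)C)C(C)C)c(OC)c1 | intermediate
9 | tert-butyldimethylsilyl ether of 8 | CC(C)(C)[Si](C)(C)OC/C(Oc1c(OC)cc(CC=C)cc1OC)=C/c1cc(OC)c(O[Si](C(C)C)(C(C)C)C(C)C)c(OC)c1 | intermediate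
10 | bis(isopinocampheylboryl) adduct of 9 (boron on C7 and on the propyl terminus) | COc1cc([C@@H]([BH][C@H]2C[C@H]3C[C@@H]([C@@H]2C)C3(C)C)[C@H](CO[Si](C)(C)C(C)(C)C)Oc2c(OC)cc(CCC[BH][C@H]3C[C@H]4C[C@@H]([C@@H]3C)C4(C)C)cc2OC)cc(OC)c1O[Si](C(C)C)(C(C)C)C(C)C | intermediate
11 | (1R,2S)-3-(tert-butyldimethylsilyloxy)-1-[3,5-dimethoxy-4-(triisopropylsilyloxy)phenyl]-2-[4-(3-hydroxypropyl)-2,6-dimethoxyphenoxy]propan-1-ol | COc1cc([C@@H](O)[C@H](CO[Si](C)(C)C(C)(C)C)Oc2c(OC)cc(CCCO)cc2OC)cc(OC)c1O[Si](C(C)C)(C(C)C)C(C)C | intermediate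
12 | (1R,2S)-1-(4-hydroxy-3,5-dimethoxyphenyl)-2-[4-(3-hydroxypropyl)-2,6-dimethoxyphenoxy]propane-1,3-diol | COc1cc([C@@H](O)[C@H](CO)Oc2c(OC)cc(CCCO)cc2OC)cc(OC)c1O | target

**Step count**

Total steps: 8. Longest linear sequence: 7 (steps 2 to 8, from triethyl phosphonoacetate).

**Steps most likely to fail**

Step 7 (proposed new method). Two things may go wrong: the borane may discriminate poorly between the two faces of the flat enol ether, or the C7 borane may expel the neighbouring aryloxy group before it is oxidised. The fallback gives up the hydroboration and uses the classical aldol construction of arylglycerol β‑aryl ethers with a resolution; it sets out from 5 and 2 and rejoins the route at 12. Phenol 5 would be alkylated with ethyl bromoacetate (K2CO3, acetone, reflux) to ethyl 2-(4-allyl-2,6-dimethoxyphenoxy)acetate F1. Its lithium enolate (LiN(iPr)2, THF, −78 °C) would be added to aldehyde 2; this addition is expected to favour the erythro adduct, and after chromatographic removal of the threo isomer it should leave racemic erythro ethyl 2-(4-allyl-2,6-dimethoxyphenoxy)-3-[3,5-dimethoxy-4-(triisopropylsilyloxy)phenyl]-3-hydroxypropanoate F2. Preparative chromatography on a cellulose‑carbamate chiral stationary phase would deliver the (2R,3R) enantiomer F3. LiBH4 in THF would reduce the ester to (1R,2S)-2-(4-allyl-2,6-dimethoxyphenoxy)-1-[3,5-dimethoxy-4-(triisopropylsilyloxy)phenyl]propane-1,3-diol F4. Excess 9‑BBN followed by H2O2/aq NaOAc would turn the allyl group into the propanol arm, giving (1R,2S)-1-[3,5-dimethoxy-4-(triisopropylsilyloxy)phenyl]-2-[4-(3-hydroxypropyl)-2,6-dimethoxyphenoxy]propane-1,3-diol F5. Buffered Bu4NF as in step 8 would then give 12.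

Step 3. The carbenoid may be diverted into cyclopropanation of the allyl group or into dimerisation while insertion into the hindered, hydrogen‑bonded phenol lags. The fallback makes the C8–O4′ bond by Williamson etherification and the C7=C8 bond by a Perkin condensation, so no phosphonate is needed; it sets out from 5 and 2 and rejoins at 7. Phenol 5 would be heated with ClCH2CO2Na in aq NaOH (90 °C) and acidified to give 2-(4-allyl-2,6-dimethoxyphenoxy)acetic acid F6. Perkin–Oglialoro condensation with aldehyde 2 (Ac2O, Et3N, 110 °C, aqueous work‑up) should give, under thermodynamic control, (Z)-2-(4-allyl-2,6-dimethoxyphenoxy)-3-[3,5-dimethoxy-4-(triisopropylsilyloxy)phenyl]acrylic acid F7. Esterification with EtI and K2CO3 in DMF would give 7.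

Step 4. The hindered phosphonate anion may add sluggishly to the electron‑rich aldehyde, or the olefination may give a Z/E mixture that is hard to separate. The fallback forms the double bond stepwise by aldol addition and E1cB elimination under thermodynamic control; it sets out from 5 and 2 and rejoins at 8. Phenol 5 would be alkylated with methyl bromoacetate (K2CO3, acetone) to methyl 2-(4-allyl-2,6-dimethoxyphenoxy)acetate F8. Its lithium enolate (LiN(iPr)2, THF, −78 °C) would add to 2 to give methyl 2-(4-allyl-2,6-dimethoxyphenoxy)-3-[3,5-dimethoxy-4-(triisopropylsilyloxy)phenyl]-3-hydroxypropanoate F9 as a diastereomer mixture. Acetylation (Ac2O, DMAP, pyridine) would give the 3‑acetoxy ester F10. DBU in toluene at 60 °C should eliminate acetate through the ester enolate to methyl (Z)-2-(4-allyl-2,6-dimethoxyphenoxy)-3-[3,5-dimethoxy-4-(triisopropylsilyloxy)phenyl]acrylate F11. iBu2AlH under the conditions of step 5 would then give 8.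

**Further compounds**

F1 | step 7 | ethyl 2-(4-allyl-2,6-dimethoxyphenoxy)acetate | CCOC(=O)COc1c(OC)cc(CC=C)cc1OC
F2 | step 7 | racemic erythro ethyl 2-(4-allyl-2,6-dimethoxyphenoxy)-3-[3,5-dimethoxy-4-(triisopropylsilyloxy)phenyl]-3-hydroxypropanoate, the (2R,3R)/(2S,3S) pair | COc1cc([C@@H](O)[C@H](C(=O)OCC)Oc2c(OC)cc(CC=C)cc2OC)cc(OC)c1O[Si](C(C)C)(C(C)C)C(C)C.COc1cc([C@H](O)[C@@H](C(=O)OCC)Oc2c(OC)cc(CC=C)cc2OC)cc(OC)c1O[Si](C(C)C)(C(C)C)C(C)C
F3 | step 7 | ethyl (2R,3R)-2-(4-allyl-2,6-dimethoxyphenoxy)-3-[3,5-dimethoxy-4-(triisopropylsilyloxy)phenyl]-3-hydroxypropanoate | COc1cc([C@@H](O)[C@H](C(=O)OCC)Oc2c(OC)cc(CC=C)cc2OC)cc(OC)c1O[Si](C(C)C)(C(C)C)C(C)C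
F4 | step 7 | (1R,2S)-2-(4-allyl-2,6-dimethoxyphenoxy)-1-[3,5-dimethoxy-4-(triisopropylsilyloxy)phenyl]propane-1,3-diol | COc1cc([C@@H](O)[C@H](CO)Oc2c(OC)cc(CC=C)cc2OC)cc(OC)c1O[Si](C(C)C)(C(C)C)C(C)C
F5 | step 7 | (1R,2S)-1-[3,5-dimethoxy-4-(triisopropylsilyloxy)phenyl]-2-[4-(3-hydroxypropyl)-2,6-dimethoxyphenoxy]propane-1,3-diol | COc1cc([C@@H](O)[C@H](CO)Oc2c(OC)cc(CCCO)cc2OC)cc(OC)c1O[Si](C(C)C)(C(C)C)C(C)C
F6 | step 3 | 2-(4-allyl-2,6-dimethoxyphenoxy)acetic acid | OC(=O)COc1c(OC)cc(CC=C)cc1OC
F7 | step 3 | (Z)-2-(4-allyl-2,6-dimethoxyphenoxy)-3-[3,5-dimethoxy-4-(triisopropylsilyloxy)phenyl]acrylic acid | OC(=O)/C(Oc1c(OC)cc(CC=C)cc1OC)=C/c1cc(OC)c(O[Si](C(C)C)(C(C)C)C(C)C)c(OC)c1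
F8 | step 4 | methyl 2-(4-allyl-2,6-dimethoxyphenoxy)acetate | COC(=O)COc1c(OC)cc(CC=C)cc1OC
F9 | step 4 | methyl 2-(4-allyl-2,6-dimethoxyphenoxy)-3-[3,5-dimethoxy-4-(triisopropylsilyloxy)phenyl]-3-hydroxypropanoate (mixture of diastereomers) | COC(=O)C(Oc1c(OC)cc(CC=C)cc1OC)C(O)c1cc(OC)c(O[Si](C(C)C)(C(C)C)C(C)C)c(OC)c1
F10 | step 4 | methyl 3-acetoxy-2-(4-allyl-2,6-dimethoxyphenoxy)-3-[3,5-dimethoxy-4-(triisopropylsilyloxy)phenyl]propanoate (mixture of diastereomers) | COC(=O)C(Oc1c(OC)cc(CC=C)cc1OC)C(OC(C)=O)c1cc(OC)c(O[Si](C(C)C)(C(C)C)C(C)C)c(OC)c1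
F11 | step 4 | methyl (Z)-2-(4-allyl-2,6-dimethoxyphenoxy)-3-[3,5-dimethoxy-4-(triisopropylsilyloxy)phenyl]acrylate | COC(=O)/C(Oc1c(OC)cc(CC=C)cc1OC)=C/c1cc(OC)c(O[Si](C(C)C)(C(C)C)C(C)C)c(OC)c1
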